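## The problem

Target 33 is a biflavonoid. An isoflavan (benzo ring A, pyran ring C, 3-hydroxy-2,4-dimethoxyphenyl ring B) is bonded through its C4 to C6 of (2S)-naringenin (benzo ring D, pyranone ring F, 4-hydroxyphenyl ring E). C4 therefore carries two arenes (ring A and the 2,6-dioxygenated ring D) and the adjacent C3 carries ring B: a 1,1,2-triarylethane in which every arene has an ortho oxygen. Three stereocentres are needed. C3 (R) and C4 (S) are adjacent and trans, so one can be tied to the other. C2 of ring F (S) lies beyond ring D, out of reach of substrate control, and needs a catalyst. The C4–ring D bond is acid-labile: ipso protonation of the phloroglucinol-type ring D releases a C4 cation stabilised by O1 and the 7-oxygen of ring A, and that cation can also lose H3 and erase C3. The flavanone opens to its 2'-hydroxychalcone under base, which racemises C2 of ring F, so the five phenols must be freed under neutral conditions. The feature that makes the key step possible is that C3–C4 with its three aryl groups is the saturated image of an E alkene ring D–CH=CH–B: C4 is the β-carbon already bearing ring D, C3 is the boron-bearing carbon, and boron marks the place of C2. Ring D, until ring F is built, is a symmetric 2,6-dioxygenated 4-oxygenated phenyl group, so the two positions next to its unique para oxygen are equivalent.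

## Retrosynthesis

**33 from 32.** The five phenolic O–H bonds are traced to five O–benzyl bonds in 32. Benzyl is preferred to acetal or silyl protection because hydrogenolysis is neutral; acid threatens the C4–ring D bond and base or fluoride opens the flavanone. The skeleton is unchanged. The forward step must cleave five benzyl ethers without reducing the ketone or the benzylic C2–O1 bond of ring F.

**32 from 30 and 31.** The C2–ring E bond of ring F is cut, giving chromone 30 and arylboronic acid 31. Cutting O1–C2 instead (oxa-Michael closure of a ring-opened enone) offers no reliable control of C2. Chromone 30 has no stereocentre in ring F and 31 is commercial. The forward reaction must be a catalyst-controlled conjugate arylation, since the isoflavan centres are too remote to help or hinder.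

**30 from 26 via 27 and 28.** Ring F is removed by cutting O1–C2 (conjugate addition of the phenol to ynone 29) and C4–C4a (ortho-formylation of phenol 26, then addition of an ethynyl unit to aldehyde 27 and oxidation of carbinol 28). A Friedel–Crafts acylation would be shorter but needs acid on the most acid-sensitive intermediate. Phenol 26 has a symmetric ring D, so no regiochemical question arises. The forward sequence must stay neutral or basic.

**26 from 24 via 25.** The silyl ether on the para oxygen of ring D is restored (25), then O1–C2 of ring C is cut to give phenol–primary alcohol 24. Etherification of a primary alcohol by the ring A phenol touches no stereocentre. The precursor is acyclic. The forward reaction is a six-membered Mitsunobu closure.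

**24 from 20 via 22.** The acetal on the ring A oxygen is restored (22), and C2 is then excised: the C2–C3 bond is cut back to a C3–boron bond in 20. Boron is the natural placeholder because a one-carbon homologation with retention followed by oxidation turns C–B into C–CH2–OH. The forward steps must insert one carbon into a hindered secondary boronic ester and unmask the phenol without acid.

**20 from 9, 18 and 14 (key disconnection).** The C3–ring B bond and the C4–C4a bond are cut together. This leaves E alkenyl boronate 9 (ring D on the β-carbon), aryllithium 18 (ring B) and aryl triflate 14 (ring A). The cut is preferred to forming C4–ring D by Friedel–Crafts chemistry (acid, risk to C3) because anti addition across a defined alkene fixes the C3/C4 relationship mechanistically, and one chiral ligand sets the absolute sense. The hindered 2,6-disubstituted ring is placed on the alkene, not on the electrophile. The boron carries the hindered diol 7, not a smaller diol, because β-substituted alkenyl boronates with small diols are known to divert to direct Suzuki–Miyaura coupling. Three fragments of similar size replace a congested triarylethane.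

**Fragments.** Boronate 9 comes from alkyne 5 and diol 7 by hydroboration and ester exchange. Alkyne 5 comes from aldehyde 3 (via dibromoalkene 4), and 3 from 2,4,6-trihydroxybenzaldehyde 1 by para-silylation (2) and benzylation. Diol 7 comes from acenaphthoquinone 6. Triflate 14 comes from 4-(benzyloxy)-2-hydroxybenzaldehyde 10 through acetal 11, Dakin oxidation to phenol 13 and triflation. Aryllithium 18 comes from bromide 17, made from 2,6-dimethoxyphenol 15 via benzyl ether 16.

## Roads not taken

Alternative 1: The cut is through ring F at C4a–C4, C4–C3 and O1–C2. In the forward step an ortho-iodophenol A1 (phenol 26 iodinated next to its hydroxyl) and arylacetylene A2 are joined in a palladium-catalysed carbonylative coupling followed by 6-endo cyclisation, giving flavone A3. Its merit is brevity: ring F and ring E arrive in two operations from 26, against four in the chosen route, and A2 is commercial. Its weak points are that A3 is flat at C2, so the stereocentre still has to be made by enantioselective reduction of a hindered 5-alkoxyflavone in the presence of five benzyl ethers, for which no dependable method exists; 5-exo closure to an aurone competes; and the step does nothing for C3 and C4, which remain the hard part. On ring F step count this road is better. The chosen plan sets against it a key step that solves the triarylethane with two stereocentres and an endgame in which C2 is set by a catalytic arylation.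

Alternative 2: The cut is at C4a–C4 and C8a–O1 of the flavanone. In the forward step, fluoride-induced aryne generation from ortho-silylaryl triflate A4 across C4a–C8a is followed by formal insertion into the acyl–oxygen bond of cinnamic acid A5, giving 2'-hydroxychalcone A6. Its merit is that the benzyloxy group flanking the aryne directs oxygen to C8a and the acyl carbon to C4a without any acid, and all carbons of ring F and ring E arrive at once. Its weak points are that A4 requires several steps of halogenation, silyl transfer and triflation on an advanced isoflavan, that the reactive intermediate meets three other electron-rich arenes in the same molecule, and that A6 closes to both C2 epimers. The regiocontrol is elegant, but the chosen plan does not need it because ring D is symmetric when ring F is started. The chosen plan also controls C2, which this road does not.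

Alternative 3: The cut is at C3–C4 and O1–C2 of ring C. In the forward step ortho-hydroxybenzhydrol A7 ionises under a mild acid co-catalyst and is trapped at C4 by arylacetaldehyde A8 under chiral secondary-amine catalysis, closing ring C as the trans lactol A9. This is a real competitor: ring C is closed in the key step, the fragments are simple, no organolithium, boron ligand or homologation is needed, and the epimerisable C3 lets the trans isomer accumulate. Its weak points are that facial control must be exerted on a methide carbon carrying a 2,6-dibenzyloxyaryl group and an exceptionally stabilised cation, so addition may be reversible and erode C4; that acid is present exactly where the skeleton is most sensitive; and that A9 still needs reduction and re-closure, which returns most of the saved steps. It is probably as short as the chosen route to the chroman. The chosen plan sets against it a relative configuration fixed by alkene geometry and anti addition, not by equilibration, and no acid after the diarylmethine exists. This chemistry is kept as the fallback for the key step.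

Key step: step 12

Assumption: the (Sp,Sp) ligand of step 12 and the (S) ligand of step 20 are taken, by analogy with simpler alkenyl boronates and with cyclic enones, to give the senses drawn; both ligands are available in either enantiomeric form should a sense prove reversed.

## Route

Step 1
Reactants: 1 2,4,6-trihydroxybenzaldehyde
Product: 2 2,6-dihydroxy-4-(triisopropylsilyloxy)benzaldehyde
Conditions: TIPSCl (1.0 equiv), imidazole, CH2Cl2/DMF, 0 °C
Reagents that add atoms: triisopropylsilyl chloride, CC(C)[Si](Cl)(C(C)C)C(C)C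
Why: Selective O-silylation; the 4-hydroxyl is the most acidic (para to the formyl group) and the least hindered, while the 2- and 6-hydroxyls flank the carbonyl and are hydrogen-bonded to it, so a bulky silyl chloride should take the para position.

Step 2
Reactants: 2 2,6-dihydroxy-4-(triisopropylsilyloxy)benzaldehyde
Product: 3 2,6-bis(benzyloxy)-4-(triisopropylsilyloxy)benzaldehyde
Conditions: BnOH, PPh3, DIAD, THF, 0 °C → rt
Reagents that add atoms: benzyl alcohol, OCc1ccccc1
Why: Double Mitsunobu etherification of the acidic ortho-formyl phenols under neutral conditions; carbonate-mediated benzylation is avoided because it can strip an aryl silyl ether para to a formyl group.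

Step 3
Reactants: 3 2,6-bis(benzyloxy)-4-(triisopropylsilyloxy)benzaldehyde
Product: 4 [3,5-bis(benzyloxy)-4-(2,2-dibromoethenyl)phenoxy]triisopropylsilane
Conditions: CBr4, PPh3, CH2Cl2, 0 °C
Reagents that add atoms: carbon tetrabromide, BrC(Br)(Br)Br
Why: Dibromo-olefination of an aldehyde with the ylide from CBr4 and PPh3 (first stage of the Corey–Fuchs sequence), which tolerates di-ortho-alkoxy benzaldehydes.

Step 4
Reactants: 4 [3,5-bis(benzyloxy)-4-(2,2-dibromoethenyl)phenoxy]triisopropylsilane
Product: 5 [3,5-bis(benzyloxy)-4-ethynylphenoxy]triisopropylsilane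
Conditions: n-BuLi (2.1 equiv), THF, −78 °C; then H2O
Reagents that add atoms: none
Why: Second stage of the Corey–Fuchs sequence: bromine–lithium exchange, 1,2-shift of the carbenoid to the alkyne and deprotonation to the acetylide, which is protonated on quench; benzyl and silyl ethers are inert at −78 °C.

Step 5
Reactants: 6 acenaphthoquinone
Product: 7 cis-1,2-dimethyl-1,2-dihydroacenaphthylene-1,2-diol (meso)
Conditions: MeMgBr (2.5 equiv), THF, 0 °C → rt; recrystallisation
Reagents that add atoms: methylmagnesium bromide, C[Mg]Br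
Why: Double Grignard addition to a 1,2-diketone; the cis (meso) diol, the only isomer able to bridge one boron atom on the rigid five-membered ring, is purified by crystallisation.

Step 6
Reactants: 5 [3,5-bis(benzyloxy)-4-ethynylphenoxy]triisopropylsilane, 7 cis-1,2-dimethyl-1,2-dihydroacenaphthylene-1,2-diol
Product: 9 (E)-2-[2,6-bis(benzyloxy)-4-(triisopropylsilyloxy)phenyl]ethenylboronic acid cis-1,2-dimethylacenaphthene-1,2-diyl ester, via catechol boronate 8 (not isolated)
Conditions: catecholborane, THF, 70 °C; then 7, rt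
Reagents that add atoms: catecholborane, [BH]1Oc2ccccc2O1
Why: Syn, anti-Markovnikov hydroboration of a terminal alkyne gives the E alkenyl catechol boronate, and the labile catechol ester exchanges with the aliphatic diol; the free boronic acid of this electron-rich styrene is never exposed to water.

Step 7
Reactants: 10 4-(benzyloxy)-2-hydroxybenzaldehyde
Product: 11 4-(benzyloxy)-2-(methoxymethoxy)benzaldehyde
Conditions: MOMCl, i-Pr2NEt, CH2Cl2, 0 °C → rt
Reagents that add atoms: chloromethyl methyl ether, COCCl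
Why: Standard acetal protection of a phenol; the acetal cannot migrate to the neighbouring oxygen that step 8 creates, as a silyl or acyl group would.

Step 8
Reactants: 11 4-(benzyloxy)-2-(methoxymethoxy)benzaldehyde
Product: 13 4-(benzyloxy)-2-(methoxymethoxy)phenol, via aryl formate 12 (not isolated)
Conditions: mCPBA, CH2Cl2, 0 °C → rt; then K2CO3 (cat.), MeOH, rt
Reagents that add atoms: 3-chloroperoxybenzoic acid, OOC(=O)c1cccc(Cl)c1
Why: Dakin-type Baeyer–Villiger oxidation; the electron-rich aryl group migrates in preference to hydride, and the formate is removed by methanolysis.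

Step 9
Reactants: 13 4-(benzyloxy)-2-(methoxymethoxy)phenol
Product: 14 4-(benzyloxy)-2-(methoxymethoxy)phenyl trifluoromethanesulfonate
Conditions: Tf2O, pyridine, CH2Cl2, 0 °C
Reagents that add atoms: trifluoromethanesulfonic anhydride, O=S(=O)(OS(=O)(=O)C(F)(F)F)C(F)(F)F
Why: O-Sulfonylation of a phenol; the pyridine buffer keeps the acetal intact.

Step 10
Reactants: 15 2,6-dimethoxyphenol
Product: 16 2-(benzyloxy)-1,3-dimethoxybenzene
Conditions: BnBr, K2CO3, DMF, rt
Reagents that add atoms: benzyl bromide, BrCc1ccccc1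
Why: Williamson etherification of a phenol.

Step 11
Reactants: 16 2-(benzyloxy)-1,3-dimethoxybenzene
Product: 17 2-(benzyloxy)-4-bromo-1,3-dimethoxybenzene
Conditions: NBS, MeCN, 0 °C → rt
Reagents that add atoms: N-bromosuccinimide, O=C1CCC(=O)N1Br
Why: Electrophilic aromatic bromination; C4 is para to one methoxy group and ortho to the other, whereas C5 is activated only by the central, twisted benzyloxy group, as in the known 4-bromination of 1,2,3-trialkoxybenzenes.

Step 12
Reactants: 17 2-(benzyloxy)-4-bromo-1,3-dimethoxybenzene, 9 (E)-2-[2,6-bis(benzyloxy)-4-(triisopropylsilyloxy)phenyl]ethenylboronic acid cis-1,2-dimethylacenaphthene-1,2-diyl ester, 14 4-(benzyloxy)-2-(methoxymethoxy)phenyl trifluoromethanesulfonate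
Product: 20 [(1R,2S)-1-[3-(benzyloxy)-2,4-dimethoxyphenyl]-2-[4-(benzyloxy)-2-(methoxymethoxy)phenyl]-2-[2,6-bis(benzyloxy)-4-(triisopropylsilyloxy)phenyl]ethyl]boronic acid cis-1,2-dimethylacenaphthene-1,2-diyl ester (anti), via aryllithium 18 (not isolated), via lithium borate complex 19 (not isolated)
Conditions: t-BuLi (2 equiv), Et2O, −78 °C; 9, THF, −78 °C → rt; then 14, Pd(OAc)2 (3 mol %), (Sp,Sp)-Mandyphos ligand with P(3,5-Me2C6H3)2 groups (3.6 mol %), KOTf, THF, 60 °C
Reagents that add atoms: none
Why: Aryllithium 18 adds to boron of 9 to give borate 19; zerovalent palladium, formed from Pd(OAc)2 and the bisphosphine, inserts into the C–O bond of triflate 14, and the cationic arylpalladium binds the alkene of 19 and induces a 1,2-metallate shift in which ring B moves from boron to C3 anti to palladium at C4, after which reductive elimination joins ring A to C4 with retention. The closest known reaction type is the palladium-catalysed enantioselective conjunctive cross-coupling of β-substituted alkenylboron ate complexes with aryl triflates. No ring is closed. C4 is set by the ligand, which is expected to place palladium on the Re face of C4; C3 follows from C4 because migration is anti and the alkene is E, giving the anti diastereomer that maps onto the trans chroman. The step needs the metallate shift to outrun direct transmetalation from boron to palladium: the hindered diol on boron blocks that path, the triflate keeps palladium cationic and KOTf removes bromide, a known inhibitor. Aryl migrates in preference to the boron-bound oxygens, and fast reductive elimination from the benzylic palladium intermediate should forestall β-hydride loss.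

Step 13
Reactants: 20 [(1R,2S)-1-[3-(benzyloxy)-2,4-dimethoxyphenyl]-2-[4-(benzyloxy)-2-(methoxymethoxy)phenyl]-2-[2,6-bis(benzyloxy)-4-(triisopropylsilyloxy)phenyl]ethyl]boronic acid cis-1,2-dimethylacenaphthene-1,2-diyl ester
Product: 22 (2R,3S)-2-[3-(benzyloxy)-2,4-dimethoxyphenyl]-3-[4-(benzyloxy)-2-(methoxymethoxy)phenyl]-3-[2,6-bis(benzyloxy)-4-(triisopropylsilyloxy)phenyl]propan-1-ol, via homologated boronate 21 (not isolated)
Conditions: BrCH2Cl, n-BuLi, THF, −78 °C → rt; then NaBO3·4H2O, THF/H2O, rt
Reagents that add atoms: bromochloromethane, ClCBr; sodium perborate, [Na+].[O-]OB=O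
Why: Matteson homologation: chloromethyllithium made in the presence of the ester adds to boron and the C3 group migrates to carbon with retention, displacing chloride; mild perborate oxidation of the primary C–B bond then gives the alcohol without attacking the aryl silyl ether.

Step 14
Reactants: 22 (2R,3S)-2-[3-(benzyloxy)-2,4-dimethoxyphenyl]-3-[4-(benzyloxy)-2-(methoxymethoxy)phenyl]-3-[2,6-bis(benzyloxy)-4-(triisopropylsilyloxy)phenyl]propan-1-ol
Product: 24 (2R,3S)-2-[3-(benzyloxy)-2,4-dimethoxyphenyl]-3-[4-(benzyloxy)-2-hydroxyphenyl]-3-[2,6-bis(benzyloxy)-4-(triisopropylsilyloxy)phenyl]propan-1-ol, via bis(trimethylsilyl) ether 23 (not isolated)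
Conditions: TMSOTf, 2,2'-bipyridyl, MeCN, 0 °C → rt; then H2O
Reagents that add atoms: none
Why: Buffered silyl triflate cleavage of an aromatic methoxymethyl ether: the acetal is exchanged for a trimethylsilyl ether that hydrolyses on work-up, so no Brønsted acid meets the acid-labile diarylmethine; benzyl, methyl and triisopropylsilyl ethers are untouched.

Step 15
Reactants: 24 (2R,3S)-2-[3-(benzyloxy)-2,4-dimethoxyphenyl]-3-[4-(benzyloxy)-2-hydroxyphenyl]-3-[2,6-bis(benzyloxy)-4-(triisopropylsilyloxy)phenyl]propan-1-ol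
Product: 25 (3R,4S)-7-(benzyloxy)-3-[3-(benzyloxy)-2,4-dimethoxyphenyl]-4-[2,6-bis(benzyloxy)-4-(triisopropylsilyloxy)phenyl]chromane (trans)
Conditions: PPh3, DIAD, THF (dilute), 0 °C → rt
Reagents that add atoms: none
Why: Intramolecular Mitsunobu etherification (6-exo-tet) of the only free phenol with the primary alcohol closes ring C; the reacting carbon is a CH2, so C3 and C4 are untouched.

Step 16
Reactants: 25 (3R,4S)-7-(benzyloxy)-3-[3-(benzyloxy)-2,4-dimethoxyphenyl]-4-[2,6-bis(benzyloxy)-4-(triisopropylsilyloxy)phenyl]chromane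
Product: 26 3,5-bis(benzyloxy)-4-[(3R,4S)-7-(benzyloxy)-3-[3-(benzyloxy)-2,4-dimethoxyphenyl]chroman-4-yl]phenol
Conditions: TBAF, THF, 0 °C; aq NH4Cl
Reagents that add atoms: none
Why: Fluoride cleavage of an aryl silyl ether frees the one oxygen of ring D that will become O1 of ring F.

Step 17
Reactants: 26 3,5-bis(benzyloxy)-4-[(3R,4S)-7-(benzyloxy)-3-[3-(benzyloxy)-2,4-dimethoxyphenyl]chroman-4-yl]phenol
Product: 27 2,4-bis(benzyloxy)-3-[(3R,4S)-7-(benzyloxy)-3-[3-(benzyloxy)-2,4-dimethoxyphenyl]chroman-4-yl]-6-hydroxybenzaldehyde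
Conditions: MgCl2, Et3N, (CH2O)n, MeCN, reflux
Reagents that add atoms: paraformaldehyde (as formaldehyde), C=O
Why: Casiraghi–Skattebøl ortho-formylation: the magnesium phenoxide delivers formaldehyde only ortho to the free hydroxyl and a second formaldehyde oxidises the benzylic alkoxide; the two ortho positions of ring D are equivalent, no other ring has a free phenol, and the medium is basic.

Step 18
Reactants: 27 2,4-bis(benzyloxy)-3-[(3R,4S)-7-(benzyloxy)-3-[3-(benzyloxy)-2,4-dimethoxyphenyl]chroman-4-yl]-6-hydroxybenzaldehyde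
Product: 28 1-[2,4-bis(benzyloxy)-3-[(3R,4S)-7-(benzyloxy)-3-[3-(benzyloxy)-2,4-dimethoxyphenyl]chroman-4-yl]-6-hydroxyphenyl]prop-2-yn-1-ol (both carbinol epimers)
Conditions: HC≡CMgBr (excess), THF, 0 °C; aq NH4Cl; used crude
Reagents that add atoms: ethynylmagnesium bromide, C#C[Mg]Br
Why: Grignard addition to the aldehyde after deprotonation of the phenol; the new carbinol centre is removed in the next step.

Step 19
Reactants: 28 1-[2,4-bis(benzyloxy)-3-[(3R,4S)-7-(benzyloxy)-3-[3-(benzyloxy)-2,4-dimethoxyphenyl]chroman-4-yl]-6-hydroxyphenyl]prop-2-yn-1-ol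
Product: 30 5,7-bis(benzyloxy)-6-[(3R,4S)-7-(benzyloxy)-3-[3-(benzyloxy)-2,4-dimethoxyphenyl]chroman-4-yl]-4H-chromen-4-one, via ynone 29 (not isolated)
Conditions: MnO2, CH2Cl2, rt; filter; K2CO3 (cat.), acetone, rt
Reagents that add atoms: none
Why: MnO2 oxidation of a benzylic propargylic alcohol gives the ortho-hydroxyaryl ynone, whose phenoxide adds to the unsubstituted alkyne terminus (6-endo-dig oxa-Michael) to close the chromone without acid.

Step 20
Reactants: 30 5,7-bis(benzyloxy)-6-[(3R,4S)-7-(benzyloxy)-3-[3-(benzyloxy)-2,4-dimethoxyphenyl]chroman-4-yl]-4H-chromen-4-one, 31 4-(benzyloxy)phenylboronic acid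
Product: 32 (2S)-5,7-bis(benzyloxy)-2-[4-(benzyloxy)phenyl]-6-[(3R,4S)-7-(benzyloxy)-3-[3-(benzyloxy)-2,4-dimethoxyphenyl]chroman-4-yl]chroman-4-one
Conditions: [Rh(OH){(S)-MeO-F12-BIPHEP}]2 (3 mol % Rh), toluene/H2O, 20 °C
Reagents that add atoms: none
Why: Hayashi–Miyaura asymmetric 1,4-addition of an arylboronic acid to a chromone, a reaction known for 5,7-dioxygenated chromones with this electron-poor bisphosphine; the arylrhodium species inserts C2=C3 on the face chosen by the ligand and water protonates the enolate, so C2 is set by the catalyst alone, and the base-free medium prevents ring-opening of the flavanone.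

Step 21
Reactants: 32 (2S)-5,7-bis(benzyloxy)-2-[4-(benzyloxy)phenyl]-6-[(3R,4S)-7-(benzyloxy)-3-[3-(benzyloxy)-2,4-dimethoxyphenyl]chroman-4-yl]chroman-4-one
Product: 33 (2S)-5,7-dihydroxy-6-[(3R,4S)-7-hydroxy-3-(3-hydroxy-2,4-dimethoxyphenyl)chroman-4-yl]-2-(4-hydroxyphenyl)chroman-4-one
Conditions: H2 (1 atm), Pd/C, EtOAc/MeOH, rt
Reagents that add atoms: none
Why: Hydrogenolysis of five aryl benzyl ethers under neutral conditions, as used for benzyl-protected naringenin; short reaction time at ambient pressure spares the ketone and the benzylic C2–O1 bond, and no acid or base meets the C4–ring D bond or the flavanone.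

## Compound list

1 | 2,4,6-trihydroxybenzaldehyde | O=Cc1c(O)cc(O)cc1O | starting material
2 | 2,6-dihydroxy-4-(triisopropylsilyloxy)benzaldehyde | O=Cc1c(O)cc(O[Si](C(C)C)(C(C)C)C(C)C)cc1O | intermediate
3 | 2,6-bis(benzyloxy)-4-(triisopropylsilyloxy)benzaldehyde | O=Cc1c(OCc2ccccc2)cc(O[Si](C(C)C)(C(C)C)C(C)C)cc1OCc1ccccc1 | intermediate
4 | [3,5-bis(benzyloxy)-4-(2,2-dibromoethenyl)phenoxy]triisopropylsilane | BrC(Br)=Cc1c(OCc2ccccc2)cc(O[Si](C(C)C)(C(C)C)C(C)C)cc1OCc1ccccc1 | intermediate
5 | [3,5-bis(benzyloxy)-4-ethynylphenoxy]triisopropylsilane | C#Cc1c(OCc2ccccc2)cc(O[Si](C(C)C)(C(C)C)C(C)C)cc1OCc1ccccc1 | intermediate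
6 | acenaphthoquinone | O=C1C(=O)c2cccc3cccc1c23 | starting material
7 | cis-1,2-dimethyl-1,2-dihydroacenaphthylene-1,2-diol (meso) | C[C@]1(O)c2cccc3cccc(c23)[C@@]1(C)O | intermediate
8 | (E)-2-{2-[2,6-bis(benzyloxy)-4-(triisopropylsilyloxy)phenyl]ethenyl}-1,3,2-benzodioxaborole | c1ccc2OB(/C=C/c3c(OCc4ccccc4)cc(O[Si](C(C)C)(C(C)C)C(C)C)cc3OCc3ccccc3)Oc2c1 | intermediate
9 | (E)-2-[2,6-bis(benzyloxy)-4-(triisopropylsilyloxy)phenyl]ethenylboronic acid cis-1,2-dimethylacenaphthene-1,2-diyl ester | C[C@]1(O2)c3cccc4cccc(c34)[C@@]1(C)OB2/C=C/c1c(OCc2ccccc2)cc(O[Si](C(C)C)(C(C)C)C(C)C)cc1OCc1ccccc1 | intermediate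
10 | 4-(benzyloxy)-2-hydroxybenzaldehyde | O=Cc1ccc(OCc2ccccc2)cc1O | starting material
11 | 4-(benzyloxy)-2-(methoxymethoxy)benzaldehyde | COCOc1cc(OCc2ccccc2)ccc1C=O | intermediate
12 | 4-(benzyloxy)-2-(methoxymethoxy)phenyl formate | COCOc1cc(OCc2ccccc2)ccc1OC=O | intermediate
13 | 4-(benzyloxy)-2-(methoxymethoxy)phenol | COCOc1cc(OCc2ccccc2)ccc1O | intermediate
14 | 4-(benzyloxy)-2-(methoxymethoxy)phenyl trifluoromethanesulfonate | COCOc1cc(OCc2ccccc2)ccc1OS(=O)(=O)C(F)(F)F | intermediate
15 | 2,6-dimethoxyphenol | COc1cccc(OC)c1O | starting material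
16 | 2-(benzyloxy)-1,3-dimethoxybenzene | COc1cccc(OC)c1OCc1ccccc1 | intermediate
17 | 2-(benzyloxy)-4-bromo-1,3-dimethoxybenzene | COc1ccc(Br)c(OC)c1OCc1ccccc1 | intermediate
18 | [3-(benzyloxy)-2,4-dimethoxyphenyl]lithium | [Li]c1ccc(OC)c(OCc2ccccc2)c1OC | intermediate
19 | lithium borate from 18 and 9 (aryl and E alkenyl groups on boron, configuration at boron undefined) | [Li+].COc1ccc([B-]2(/C=C/c3c(OCc4ccccc4)cc(O[Si](C(C)C)(C(C)C)C(C)C)cc3OCc3ccccc3)O[C@@]3(C)c4cccc5cccc(c45)[C@@]3(C)O2)c(OC)c1OCc1ccccc1 | intermediate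
20 | [(1R,2S)-1-[3-(benzyloxy)-2,4-dimethoxyphenyl]-2-[4-(benzyloxy)-2-(methoxymethoxy)phenyl]-2-[2,6-bis(benzyloxy)-4-(triisopropylsilyloxy)phenyl]ethyl]boronic acid cis-1,2-dimethylacenaphthene-1,2-diyl ester | COc1ccc([C@@H]([C@@H](c2ccc(OCc3ccccc3)cc2OCOC)c2c(OCc3ccccc3)cc(O[Si](C(C)C)(C(C)C)C(C)C)cc2OCc2ccccc2)B2O[C@@]3(C)c4cccc5cccc(c45)[C@@]3(C)O2)c(OC)c1OCc1ccccc1 | intermediate
21 | [(2R,3S)-2-[3-(benzyloxy)-2,4-dimethoxyphenyl]-3-[4-(benzyloxy)-2-(methoxymethoxy)phenyl]-3-[2,6-bis(benzyloxy)-4-(triisopropylsilyloxy)phenyl]propyl]boronic acid cis-1,2-dimethylacenaphthene-1,2-diyl ester | COc1ccc([C@@H]([C@@H](c2ccc(OCc3ccccc3)cc2OCOC)c2c(OCc3ccccc3)cc(O[Si](C(C)C)(C(C)C)C(C)C)cc2OCc2ccccc2)CB2O[C@@]3(C)c4cccc5cccc(c45)[C@@]3(C)O2)c(OC)c1OCc1ccccc1 | intermediate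
22 | (2R,3S)-2-[3-(benzyloxy)-2,4-dimethoxyphenyl]-3-[4-(benzyloxy)-2-(methoxymethoxy)phenyl]-3-[2,6-bis(benzyloxy)-4-(triisopropylsilyloxy)phenyl]propan-1-ol | COc1ccc([C@@H]([C@@H](c2ccc(OCc3ccccc3)cc2OCOC)c2c(OCc3ccccc3)cc(O[Si](C(C)C)(C(C)C)C(C)C)cc2OCc2ccccc2)CO)c(OC)c1OCc1ccccc1 | intermediate
23 | bis(trimethylsilyl) ether of 24 (aryl and primary alkyl oxygens silylated) | COc1ccc([C@@H]([C@@H](c2ccc(OCc3ccccc3)cc2O[Si](C)(C)C)c2c(OCc3ccccc3)cc(O[Si](C(C)C)(C(C)C)C(C)C)cc2OCc2ccccc2)CO[Si](C)(C)C)c(OC)c1OCc1ccccc1 | intermediate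
24 | (2R,3S)-2-[3-(benzyloxy)-2,4-dimethoxyphenyl]-3-[4-(benzyloxy)-2-hydroxyphenyl]-3-[2,6-bis(benzyloxy)-4-(triisopropylsilyloxy)phenyl]propan-1-ol | COc1ccc([C@@H]([C@@H](c2ccc(OCc3ccccc3)cc2O)c2c(OCc3ccccc3)cc(O[Si](C(C)C)(C(C)C)C(C)C)cc2OCc2ccccc2)CO)c(OC)c1OCc1ccccc1 | intermediate
25 | (3R,4S)-7-(benzyloxy)-3-[3-(benzyloxy)-2,4-dimethoxyphenyl]-4-[2,6-bis(benzyloxy)-4-(triisopropylsilyloxy)phenyl]chromane | COc1ccc([C@@H]2COc3cc(OCc4ccccc4)ccc3[C@H]2c2c(OCc3ccccc3)cc(O[Si](C(C)C)(C(C)C)C(C)C)cc2OCc2ccccc2)c(OC)c1OCc1ccccc1 | intermediate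
26 | 3,5-bis(benzyloxy)-4-[(3R,4S)-7-(benzyloxy)-3-[3-(benzyloxy)-2,4-dimethoxyphenyl]chroman-4-yl]phenol | COc1ccc([C@@H]2COc3cc(OCc4ccccc4)ccc3[C@H]2c2c(OCc3ccccc3)cc(O)cc2OCc2ccccc2)c(OC)c1OCc1ccccc1 | intermediate
27 | 2,4-bis(benzyloxy)-3-[(3R,4S)-7-(benzyloxy)-3-[3-(benzyloxy)-2,4-dimethoxyphenyl]chroman-4-yl]-6-hydroxybenzaldehyde | COc1ccc([C@@H]2COc3cc(OCc4ccccc4)ccc3[C@H]2c2c(OCc3ccccc3)cc(O)c(C=O)c2OCc2ccccc2)c(OC)c1OCc1ccccc1 | intermediate
28 | 1-[2,4-bis(benzyloxy)-3-[(3R,4S)-7-(benzyloxy)-3-[3-(benzyloxy)-2,4-dimethoxyphenyl]chroman-4-yl]-6-hydroxyphenyl]prop-2-yn-1-ol (carbinol epimers) | COc1ccc([C@@H]2COc3cc(OCc4ccccc4)ccc3[C@H]2c2c(OCc3ccccc3)cc(O)c(C(O)C#C)c2OCc2ccccc2)c(OC)c1OCc1ccccc1 | intermediate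
29 | 1-[2,4-bis(benzyloxy)-3-[(3R,4S)-7-(benzyloxy)-3-[3-(benzyloxy)-2,4-dimethoxyphenyl]chroman-4-yl]-6-hydroxyphenyl]prop-2-yn-1-one | COc1ccc([C@@H]2COc3cc(OCc4ccccc4)ccc3[C@H]2c2c(OCc3ccccc3)cc(O)c(C(=O)C#C)c2OCc2ccccc2)c(OC)c1OCc1ccccc1 | intermediate
30 | 5,7-bis(benzyloxy)-6-[(3R,4S)-7-(benzyloxy)-3-[3-(benzyloxy)-2,4-dimethoxyphenyl]chroman-4-yl]-4H-chromen-4-one | COc1ccc([C@@H]2COc3cc(OCc4ccccc4)ccc3[C@H]2c2c(OCc3ccccc3)cc3occc(=O)c3c2OCc2ccccc2)c(OC)c1OCc1ccccc1 | intermediate
31 | 4-(benzyloxy)phenylboronic acid | OB(O)c1ccc(OCc2ccccc2)cc1 | starting material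
32 | (2S)-5,7-bis(benzyloxy)-2-[4-(benzyloxy)phenyl]-6-[(3R,4S)-7-(benzyloxy)-3-[3-(benzyloxy)-2,4-dimethoxyphenyl]chroman-4-yl]chroman-4-one | COc1ccc([C@@H]2COc3cc(OCc4ccccc4)ccc3[C@H]2c2c(OCc3ccccc3)cc3c(c2OCc2ccccc2)C(=O)C[C@@H](c2ccc(OCc4ccccc4)cc2)O3)c(OC)c1OCc1ccccc1 | intermediate
33 | (2S)-5,7-dihydroxy-6-[(3R,4S)-7-hydroxy-3-(3-hydroxy-2,4-dimethoxyphenyl)chroman-4-yl]-2-(4-hydroxyphenyl)chroman-4-one | COc1ccc([C@@H]2COc3cc(O)ccc3[C@H]2c2c(O)cc3c(c2O)C(=O)C[C@@H](c2ccc(O)cc2)O3)c(OC)c1O | target

## Step count and risks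

Total: 21 steps. Longest linear sequence: 15 steps (steps 1–4, 6 and 12–21). The side branches are step 5 (diol 7), steps 7–9 (triflate 14) and steps 10–11 (bromide 17).

**Step 12 (key step).** The most likely failure is direct transmetalation of borate 19 to palladium (Suzuki–Miyaura coupling) outrunning the metallate shift. The two ortho-benzyloxy groups on the β-aryl ring shield the alkene from the cationic arylpalladium, and oxidative addition of the electron-rich ortho-alkoxy triflate is slow. A second risk is weaker facial discrimination than with simple β-alkyl substrates. The fallback abandons the boron chemistry and forms C3–C4 and O1–C2 by a quinone-methide annulation; it sets out from aldehyde 3 and bromide 17 and returns at diol 24. Aldehyde 3 would be condensed with the bromomagnesium salt of commercial 3-(benzyloxy)phenol (ortho-selective hydroxyalkylation) to give the ortho-hydroxybenzhydrol F1. Aryllithium 18, from 17, would be opened onto ethylene oxide to give the arylethanol F2, and Dess–Martin oxidation would give the arylacetaldehyde F3. F1 and F3 would be united by (R)-α,α-diphenylprolinol trimethylsilyl ether and a carboxylic acid co-catalyst in a formal [4+2] annulation to the trans lactol F4. NaBH4 reduction of F4 at low temperature opens the lactol to 24, which re-enters the route at step 15.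

**Step 13.** Chloromethyllithium decomposes above about −70 °C, and borate formation at the hindered secondary boron, flanked by three arenes and the bulky diol, may be slower than that decomposition; unreacted 20 would then be oxidised to the secondary alcohol. The fallback replaces the unstable carbenoid by a stable vinyl nucleophile; it sets out from 20 and returns at 22. Compound 20 would be treated with vinyllithium, then iodine and NaOMe (Zweifel olefination, migration with retention), to give the terminal alkene F5. Dihydroxylation and cleavage (OsO4 cat., NMO; then NaIO4) would give the aldehyde F6, which NaBH4 would reduce immediately to 22 before the α-aryl centre can epimerise.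

**Step 19 (with step 18).** The ortho-hydroxy propargylic carbinol 28 sits on a very electron-rich ring and can ionise to a quinone methide on handling. MnO2 may also attack the free phenol, and the terminal ynone 29 can oligomerise by intermolecular conjugate addition. The fallback avoids the carbinol and its oxidation; it sets out from phenol 26 and returns at chromone 30. NBS at low temperature would give the ortho-bromophenol F7. Stille coupling with tributyl(1-ethoxyvinyl)stannane would give the enol ether F8, hydrolysed on dilute acid work-up to the ortho-hydroxyacetophenone F9. Condensation with DMF dimethyl acetal would give the enaminone F10, which closes to 30 on brief treatment with mild acid; at that stage ring D is deactivated by the acyl group.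

**Step 20.** The 5-benzyloxy group lies peri to the carbonyl, which lowers the electrophilicity of the chromone and crowds the rhodium-bound enone. Insertion may be slow, protodeboronation of 31 may compete, and catalyst control may be incomplete. The fallback gives up catalyst control for separation and recycling; it sets out from 26 by way of acetophenone F9 (reached as described for step 19) and returns at 32. Claisen–Schmidt condensation of F9 with 4-(benzyloxy)benzaldehyde would give the 2'-hydroxychalcone F11. NaOAc in refluxing ethanol would close F11 to 32 and its C2 epimer F12. These are diastereomers because the isoflavan half is a single enantiomer, and would be separated by preparative chromatography. F12 would be returned to the same conditions, which re-equilibrate it through F11.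

## Further compounds

F1 | step 12 | [4-(benzyloxy)-2-hydroxyphenyl][2,6-bis(benzyloxy)-4-(triisopropylsilyloxy)phenyl]methanol (racemic) | OC(c1ccc(OCc2ccccc2)cc1O)c1c(OCc2ccccc2)cc(O[Si](C(C)C)(C(C)C)C(C)C)cc1OCc1ccccc1
F2 | step 12 | 2-[3-(benzyloxy)-2,4-dimethoxyphenyl]ethan-1-ol | COc1ccc(CCO)c(OC)c1OCc1ccccc1
F3 | step 12 | 2-[3-(benzyloxy)-2,4-dimethoxyphenyl]acetaldehyde | COc1ccc(CC=O)c(OC)c1OCc1ccccc1
F4 | step 12 | (3R,4S)-7-(benzyloxy)-3-[3-(benzyloxy)-2,4-dimethoxyphenyl]-4-[2,6-bis(benzyloxy)-4-(triisopropylsilyloxy)phenyl]chroman-2-ol (anomeric mixture) | COc1ccc([C@@H]2C(O)Oc3cc(OCc4ccccc4)ccc3[C@H]2c2c(OCc3ccccc3)cc(O[Si](C(C)C)(C(C)C)C(C)C)cc2OCc2ccccc2)c(OC)c1OCc1ccccc1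
F5 | step 13 | 3-[3-(benzyloxy)-2,4-dimethoxyphenyl]-4-[4-(benzyloxy)-2-(methoxymethoxy)phenyl]-4-[2,6-bis(benzyloxy)-4-(triisopropylsilyloxy)phenyl]but-1-ene, C3 and C4 configured as C2 and C3 of 22 | COc1ccc([C@@H]([C@@H](c2ccc(OCc3ccccc3)cc2OCOC)c2c(OCc3ccccc3)cc(O[Si](C(C)C)(C(C)C)C(C)C)cc2OCc2ccccc2)C=C)c(OC)c1OCc1ccccc1
F6 | step 13 | 2-[3-(benzyloxy)-2,4-dimethoxyphenyl]-3-[4-(benzyloxy)-2-(methoxymethoxy)phenyl]-3-[2,6-bis(benzyloxy)-4-(triisopropylsilyloxy)phenyl]propanal, configured as 22 | COc1ccc([C@@H]([C@@H](c2ccc(OCc3ccccc3)cc2OCOC)c2c(OCc3ccccc3)cc(O[Si](C(C)C)(C(C)C)C(C)C)cc2OCc2ccccc2)C=O)c(OC)c1OCc1ccccc1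
F7 | step 19 | 3,5-bis(benzyloxy)-4-[(3R,4S)-7-(benzyloxy)-3-[3-(benzyloxy)-2,4-dimethoxyphenyl]chroman-4-yl]-2-bromophenol | COc1ccc([C@@H]2COc3cc(OCc4ccccc4)ccc3[C@H]2c2c(OCc3ccccc3)cc(O)c(Br)c2OCc2ccccc2)c(OC)c1OCc1ccccc1
F8 | step 19 | 3,5-bis(benzyloxy)-4-[(3R,4S)-7-(benzyloxy)-3-[3-(benzyloxy)-2,4-dimethoxyphenyl]chroman-4-yl]-2-(1-ethoxyethenyl)phenol | COc1ccc([C@@H]2COc3cc(OCc4ccccc4)ccc3[C@H]2c2c(OCc3ccccc3)cc(O)c(C(=C)OCC)c2OCc2ccccc2)c(OC)c1OCc1ccccc1
F9 | step 19 | 1-[2,4-bis(benzyloxy)-3-[(3R,4S)-7-(benzyloxy)-3-[3-(benzyloxy)-2,4-dimethoxyphenyl]chroman-4-yl]-6-hydroxyphenyl]ethan-1-one | COc1ccc([C@@H]2COc3cc(OCc4ccccc4)ccc3[C@H]2c2c(OCc3ccccc3)cc(O)c(C(C)=O)c2OCc2ccccc2)c(OC)c1OCc1ccccc1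
F10 | step 19 | (E)-1-[2,4-bis(benzyloxy)-3-[(3R,4S)-7-(benzyloxy)-3-[3-(benzyloxy)-2,4-dimethoxyphenyl]chroman-4-yl]-6-hydroxyphenyl]-3-(dimethylamino)prop-2-en-1-one | COc1ccc([C@@H]2COc3cc(OCc4ccccc4)ccc3[C@H]2c2c(OCc3ccccc3)cc(O)c(C(=O)/C=C/N(C)C)c2OCc2ccccc2)c(OC)c1OCc1ccccc1
F11 | step 20 | (E)-1-[2,4-bis(benzyloxy)-3-[(3R,4S)-7-(benzyloxy)-3-[3-(benzyloxy)-2,4-dimethoxyphenyl]chroman-4-yl]-6-hydroxyphenyl]-3-[4-(benzyloxy)phenyl]prop-2-en-1-one | COc1ccc([C@@H]2COc3cc(OCc4ccccc4)ccc3[C@H]2c2c(OCc3ccccc3)cc(O)c(C(=O)/C=C/c3ccc(OCc4ccccc4)cc3)c2OCc2ccccc2)c(OC)c1OCc1ccccc1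
F12 | step 20 | (2R)-5,7-bis(benzyloxy)-2-[4-(benzyloxy)phenyl]-6-[(3R,4S)-7-(benzyloxy)-3-[3-(benzyloxy)-2,4-dimethoxyphenyl]chroman-4-yl]chroman-4-one (C2 epimer of 32) | COc1ccc([C@@H]2COc3cc(OCc4ccccc4)ccc3[C@H]2c2c(OCc3ccccc3)cc3c(c2OCc2ccccc2)C(=O)C[C@H](c2ccc(OCc4ccccc4)cc2)O3)c(OC)c1OCc1ccccc1
A1 | alternative 1 | 3,5-bis(benzyloxy)-4-[(3R,4S)-7-(benzyloxy)-3-[3-(benzyloxy)-2,4-dimethoxyphenyl]chroman-4-yl]-2-iodophenol | COc1ccc([C@@H]2COc3cc(OCc4ccccc4)ccc3[C@H]2c2c(OCc3ccccc3)cc(O)c(I)c2OCc2ccccc2)c(OC)c1OCc1ccccc1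
A2 | alternative 1 | 1-(benzyloxy)-4-ethynylbenzene | C#Cc1ccc(OCc2ccccc2)cc1
A3 | alternative 1 | 5,7-bis(benzyloxy)-2-[4-(benzyloxy)phenyl]-6-[(3R,4S)-7-(benzyloxy)-3-[3-(benzyloxy)-2,4-dimethoxyphenyl]chroman-4-yl]-4H-chromen-4-one | COc1ccc([C@@H]2COc3cc(OCc4ccccc4)ccc3[C@H]2c2c(OCc3ccccc3)cc3oc(-c4ccc(OCc5ccccc5)cc4)cc(=O)c3c2OCc2ccccc2)c(OC)c1OCc1ccccc1
A4 | alternative 2 | 3,5-bis(benzyloxy)-4-[(3R,4S)-7-(benzyloxy)-3-[3-(benzyloxy)-2,4-dimethoxyphenyl]chroman-4-yl]-2-(trimethylsilyl)phenyl trifluoromethanesulfonate | COc1ccc([C@@H]2COc3cc(OCc4ccccc4)ccc3[C@H]2c2c(OCc3ccccc3)cc(OS(=O)(=O)C(F)(F)F)c([Si](C)(C)C)c2OCc2ccccc2)c(OC)c1OCc1ccccc1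
A5 | alternative 2 | (E)-3-[4-(benzyloxy)phenyl]prop-2-enoic acid | OC(=O)/C=C/c1ccc(OCc2ccccc2)cc1
A6 | alternative 2 | (E)-1-[2,4-bis(benzyloxy)-3-[(3R,4S)-7-(benzyloxy)-3-[3-(benzyloxy)-2,4-dimethoxyphenyl]chroman-4-yl]-6-hydroxyphenyl]-3-[4-(benzyloxy)phenyl]prop-2-en-1-one | COc1ccc([C@@H]2COc3cc(OCc4ccccc4)ccc3[C@H]2c2c(OCc3ccccc3)cc(O)c(C(=O)/C=C/c3ccc(OCc4ccccc4)cc3)c2OCc2ccccc2)c(OC)c1OCc1ccccc1
A7 | alternative 3 | [4-(benzyloxy)-2-hydroxyphenyl][2,6-bis(benzyloxy)-4-(triisopropylsilyloxy)phenyl]methanol (racemic) | OC(c1ccc(OCc2ccccc2)cc1O)c1c(OCc2ccccc2)cc(O[Si](C(C)C)(C(C)C)C(C)C)cc1OCc1ccccc1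
A8 | alternative 3 | 2-[3-(benzyloxy)-2,4-dimethoxyphenyl]acetaldehyde | COc1ccc(CC=O)c(OC)c1OCc1ccccc1
A9 | alternative 3 | (3R,4S)-7-(benzyloxy)-3-[3-(benzyloxy)-2,4-dimethoxyphenyl]-4-[2,6-bis(benzyloxy)-4-(triisopropylsilyloxy)phenyl]chroman-2-ol (anomeric mixture) | COc1ccc([C@@H]2C(O)Oc3cc(OCc4ccccc4)ccc3[C@H]2c2c(OCc3ccccc3)cc(O[Si](C(C)C)(C(C)C)C(C)C)cc2OCc2ccccc2)c(OC)c1OCc1ccccc1
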